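## Structural features

The target is a cyclohept-2-en-1-one. Ring locants used throughout: C1 (ketone), C2 (bearing CH2OH), C3 (vinylic CH), C4 (quaternary, methyl and 4-methylpent-3-enyl), C5 (bearing the (E)-2-acyloxyvinyl arm, an enol ester of 3-methylbut-2-enoic acid), C6 (bearing 2-oxopropyl), C7 (CH2).

C4, C5 and C6 are contiguous stereocentres, (4R,5R,6S). The C4 methyl group, the C5 arm and the C6 arm lie on one face of the ring and the homoprenyl chain on the other.

Fragile groups are the E enol ester (cleaved by base, hydride or nucleophiles; its geometry has to be made, not equilibrated), the 2-(hydroxymethyl)enone, the 1,5-diketone with any aldehyde precursor at C5 (aldol, epimerisation), and the trisubstituted side-chain alkene (electrophilic oxidants, carbenes, acid).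

The real difficulty is the triad: a quaternary carbon next to two tertiary ones on a flexible seven-membered ring. The C5 and C6 arms are cis, whereas conjugate addition to a cycloheptenone would be expected to place them trans.

The key step exploits the fact that the two cis arms can be tied through the oxygen of the future methyl ketone into a six-membered lactone, C5–C(=O)–O–CH(CH3)–CH2–C6. The cis relation then becomes a ring fusion, the C5=C6 bond of that lactone is a dienophile, and the lactone is parasorbic acid, whose only stereocentre ends as the ketone carbon.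

A second feature is used later: the C1–C2=C3 enone flanked by quaternary C4 is the pattern obtained when an enolate made by conjugate addition to a cyclohexenone is expanded by one carbon.

## Logic of the disconnections

24 is taken back to 23 (O–Si bond) and 23 to 21 and 22 by cutting the enol C–O bond. The reason is that an alkenyl–boron bond carries a fixed E geometry into the enol ester, which enolisation of an aldehyde would not guarantee. The demand is a stereoretentive C–O coupling that tolerates two ketones.

21 goes back through 20 to 19 by cutting the vinyl C=C bond; the outer vinyl carbon comes from a one-carbon reagent. This reduces the C5 arm to a formyl group. The demand is an aldehyde-selective, E-selective olefination next to a quaternary carbon.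

19 goes back through 18 to 17 by oxidation-level changes only: the C5 formyl carbon and the carbinol carbon of the C6 arm are reconnected through an ester oxygen. This hides both sensitive carbonyl arms and the cis relation in one lactone ring. The demand is one global reduction and one global oxidation with the C2 hydroxymethyl group protected.

17 goes back through 16 and 15 to 14 by cutting the terminal side-chain C=C bond (cross-metathesis), the O–Si bond and the C2–CH2OH bond (coupling at a vinyl bromide). The side chain is carried as a monosubstituted alkene so that the next disconnection is chemoselective.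

14 goes back to 12 (through 13) by excising C2, that is by cutting C1–C2 and C2–C3. The seven-membered 2-functionalised enone becomes a six-membered silyl enol ether, on which facial control is reliable. The demand is an enol ether of fixed regiochemistry and a carbene that prefers it to the side-chain alkene.

12 goes back to 10 and 11 by cutting the C4–side-chain bond. Conjugate addition creates the quaternary carbon and delivers the enol ether in the one regiochemistry needed for ring expansion. The demand is attack anti to the lactone ring.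

10 goes back to 5 and 7 by cutting C4–C5 and C6–C7 (key disconnection). A cis-fused bicycle with two stereocentres becomes a monocyclic chiral-pool lactone and an achiral diene. The demand is regio- and facial selectivity with a weak dienophile and a fully substituted diene terminus.

7 comes from 6 by O-silylation of its kinetic enolate. 5 comes from 3 (through 4) by cutting the lactone C–O bond, and 3 from 1 and 2 by cutting the C–C bond made when an acetylide opens the epoxide.

## Other disconnections considered

Alternative 1: (the first that comes to mind) work on a preformed seven-membered ring by a Stork–Danheiser sequence, cutting the two C4–alkyl bonds.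
- Forward: the vinylogous ester A1 is alkylated twice at the alpha' carbon to the quaternary compound A2, then reduced and hydrolysed with enone transposition.
- Ground against: once C4 is quaternary, C5 and C6 are unactivated methylenes. Each arm would need its own desaturation and addition cycle, the Me/CH2R quaternary carbon exerts almost no facial bias on them, and the second arm would be expected trans to the first. The stereocentres are set one at a time and the route is longer.

Alternative 2: cut C4–C5 together with the C2–C7 bond of a cis-divinylcyclopropane (formal [4+3]).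
- Forward: a dirhodium tetracarboxylate such as Rh2(S-DOSP)4 decomposes diazoester A3; the vinylcarbenoid cyclopropanates diene A4, and Cope rearrangement gives cycloheptadiene A5.
- Attraction: the ring, C4 and C5 would be set in one step.
- Ground against: an electrophilic carbenoid is expected to attack a 1-oxygenated diene at the alkene remote from oxygen, so the C1 oxygen would be misplaced. Without it, C1 is a doubly allylic CH2 that would have to be oxidised in the presence of the homoprenyl alkene. The Z-homoprenyl chain of A3 can reach its own carbenoid carbon. The C6 arm would still have to be introduced cis to the C5 arm against the steric bias.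

Alternative 3: cut C4–C5 by Ireland–Claisen rearrangement and C2=C3 by ring-closing metathesis.
- Forward: neryl ester A6 rearranges through its silyl ketene acetal to acid A7, the Z alkene fixing C4 relative to C5; metathesis then closes the enone.
- Ground against: an acyclic chair transition state relays only relative configuration, so the absolute sense needs an auxiliary or a chiral boron enolate. The metathesis must join a 1,1-disubstituted enone alkene to a neopentyl vinyl group. C6 is still unsubstituted and would have to be set by a trans-selective conjugate addition.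

Key step: step 4

## Steps

Step 1
Reactants: 1 ethyl prop-2-ynoate; 2 (R)-2-methyloxirane
Product: 3 ethyl (5R)-5-hydroxyhex-2-ynoate
Conditions: n-BuLi, THF, −78 °C; then BF3·OEt2 and 2, −78 °C; aq. NH4Cl
Reagents that add atoms: none
Why: The lithium acetylide of 1 opens the BF3-activated epoxide at its unsubstituted carbon (Yamaguchi–Hirao alkynylation), so the stereocentre of 2 is carried over untouched.

Step 2
Reactants: 3 ethyl (5R)-5-hydroxyhex-2-ynoate
Product: 5 (6R)-6-methyl-5,6-dihydro-2H-pyran-2-one, via ethyl (2Z,5R)-5-hydroxyhex-2-enoate 4 (not isolated)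
Conditions: H2 (1 atm), Pd/CaCO3 poisoned with Pb(OAc)2, quinoline, EtOAc, 23 °C; then TsOH·H2O (cat.), toluene, 23 °C
Reagents that add atoms: none
Why: Lindlar semi-hydrogenation gives the Z enoate, in which the hydroxyl group can reach the ester and lactonises with loss of ethanol; this is the established route to parasorbic acid.

Step 3
Reactants: 6 (3E)-4-methoxypent-3-en-2-one
Product: 7 (3E)-4-methoxy-2-(trimethylsilyloxy)penta-1,3-diene
Conditions: LDA, THF, −78 °C; Me3SiCl, −78 → 0 °C
Reagents that add atoms: chlorotrimethylsilane C[Si](C)(C)Cl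
Why: Kinetic deprotonation of the vinylogous ester at the acetyl methyl group and O-silylation give the methyl-substituted Danishefsky-type diene with the enol ether geometry of 6 retained.

Step 4
Reactants: 5 (6R)-6-methyl-5,6-dihydro-2H-pyran-2-one; 7 (3E)-4-methoxy-2-(trimethylsilyloxy)penta-1,3-diene
Product: 10 (3R,4aS,8aS)-3,8-dimethyl-3,4,4a,5-tetrahydro-1H-isochromene-1,6(8aH)-dione, via cycloadduct silyl enol ether 8 (not isolated), via beta-methoxy ketone 9 (not isolated)
Conditions: 7 (3 equiv), BHT, toluene, 140 °C, sealed tube; then 1 M HCl, THF, 23 °C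
Reagents that add atoms: none
Why: This is a normal-demand Diels–Alder reaction (closest known type: additions of 1-alkoxy-3-siloxydienes to α,β-unsaturated lactones and enones), expected to be concerted but strongly asynchronous, the CH2 terminus of 7 bonding first to the β-carbon C4 of 5 and the methoxy-bearing terminus then to the α-carbon C3. The six-membered carbocycle closes in a [4+2] mode with both bonds formed suprafacially on the Z ring alkene, so the two new stereocentres (C5 and C6 of the target) are necessarily cis. Their absolute sense comes from the one stereocentre bought, C6 of 5: in the half-chair lactone the methyl group is pseudo-equatorial and the diene should approach the β-carbon axially from the face anti to it, as conjugate nucleophiles do. Regiochemistry requires the nucleophilic diene terminus at the lactone β-carbon and is secured by the matching polarisation of both partners; the lactone carbonyl is not expected to act as a heterodienophile under thermal conditions. The configuration at the methoxy-bearing carbon of 8 does not matter, because acid cleaves the silyl enol ether to 9 and eliminates methanol (E1cB) to the enone. The ring-fusion hydrogen next to the lactone carbonyl of 10 is acidic, but the cis fusion should be the stable one because it lets the lactone carbonyl sit pseudo-axial and avoid A(1,2) strain with the vinylic methyl group. The main demand is reactivity, since the dienophile is only moderately activated and the diene terminus is fully substituted; hence the forcing conditions and excess diene.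

Step 5
Reactants: 10 (3R,4aS,8aS)-3,8-dimethyl-3,4,4a,5-tetrahydro-1H-isochromene-1,6(8aH)-dione; 11 but-3-en-1-ylmagnesium bromide
Product: 12 (3R,4aS,8S,8aS)-8-(but-3-en-1-yl)-3,8-dimethyl-6-(trimethylsilyloxy)-3,4,4a,5,8,8a-hexahydro-1H-isochromen-1-one
Conditions: 11 (1.6 equiv), CuBr·SMe2 (10 mol %), Me3SiCl, HMPA, THF, −78 °C; Et3N, pentane work-up
Reagents that add atoms: chlorotrimethylsilane C[Si](C)(C)Cl
Why: Copper-catalysed conjugate addition of the Grignard reagent with in situ silylation creates quaternary C4 and gives the enol ether regiospecifically on the C4 side. The nucleophile should enter the convex face, anti to the lactone ring on the adjacent ring-fusion carbon, so the methyl group ends cis to the lactone carbonyl.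

Step 6
Reactants: 12 (3R,4aS,8S,8aS)-8-(but-3-en-1-yl)-3,8-dimethyl-6-(trimethylsilyloxy)-3,4,4a,5,8,8a-hexahydro-1H-isochromen-1-one
Product: 14 (3R,4aS,9R,9aS)-7-bromo-9-(but-3-en-1-yl)-3,9-dimethyl-4,4a,5,9a-tetrahydrocyclohepta[c]pyran-1,6(3H,9H)-dione, via dibromocyclopropane adduct 13 (not isolated)
Conditions: CHBr3, KOtBu, pentane, −30 → 0 °C; then toluene, pyridine (cat.), 90 °C
Reagents that add atoms: bromoform BrC(Br)Br
Why: Dibromocarbene should add to the electron-rich silyl enol ether in preference to the monosubstituted alkene. On warming, the siloxy group drives loss of bromide with disrotatory opening of the cyclopropane and release of Me3SiBr, inserting CBr between C1 and C3 (strain-release ring expansion of a gem-dihalocyclopropane). No stereocentre is formed or touched.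

Step 7
Reactants: 14 (3R,4aS,9R,9aS)-7-bromo-9-(but-3-en-1-yl)-3,9-dimethyl-4,4a,5,9a-tetrahydrocyclohepta[c]pyran-1,6(3H,9H)-dione
Product: 15 (3R,4aS,9S,9aS)-9-(but-3-en-1-yl)-7-(hydroxymethyl)-3,9-dimethyl-4,4a,5,9a-tetrahydrocyclohepta[c]pyran-1,6(3H,9H)-dione
Conditions: Bu3SnCH2OH (1.5 equiv), Pd(PPh3)4 (5 mol %), 1,4-dioxane, 90 °C
Reagents that add atoms: (tributylstannyl)methanol OC[Sn](CCCC)(CCCC)CCCC
Why: Stille coupling of the 2-bromoenone with the hydroxymethyl stannane places the CH2OH carbon on C2; the lactone and both alkenes are inert to zerovalent palladium.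

Step 8
Reactants: 15 (3R,4aS,9S,9aS)-9-(but-3-en-1-yl)-7-(hydroxymethyl)-3,9-dimethyl-4,4a,5,9a-tetrahydrocyclohepta[c]pyran-1,6(3H,9H)-dione
Product: 16 (3R,4aS,9S,9aS)-9-(but-3-en-1-yl)-7-{[tert-butyl(dimethyl)silyl]oxymethyl}-3,9-dimethyl-4,4a,5,9a-tetrahydrocyclohepta[c]pyran-1,6(3H,9H)-dione
Conditions: t-BuMe2SiCl, imidazole, DMF, 0 → 23 °C
Reagents that add atoms: tert-butyl(chloro)dimethylsilane CC(C)(C)[Si](C)(C)Cl
Why: Standard silylation of the only free hydroxyl group, so that it is the one alcohol not oxidised in step 11.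

Step 9
Reactants: 16 (3R,4aS,9S,9aS)-9-(but-3-en-1-yl)-7-{[tert-butyl(dimethyl)silyl]oxymethyl}-3,9-dimethyl-4,4a,5,9a-tetrahydrocyclohepta[c]pyran-1,6(3H,9H)-dione
Product: 17 (3R,4aS,9S,9aS)-7-{[tert-butyl(dimethyl)silyl]oxymethyl}-3,9-dimethyl-9-(4-methylpent-3-en-1-yl)-4,4a,5,9a-tetrahydrocyclohepta[c]pyran-1,6(3H,9H)-dione
Conditions: 2-methylbut-2-ene (excess), second-generation Grubbs catalyst (5 mol %), CH2Cl2, 40 °C
Reagents that add atoms: 2-methylbut-2-ene CC=C(C)C
Why: Cross-metathesis of the monosubstituted alkene with excess 2-methylbut-2-ene caps the chain as the trisubstituted alkene with loss of propene; the trisubstituted, electron-poor enone alkene is not a metathesis partner.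

Step 10
Reactants: 17 (3R,4aS,9S,9aS)-7-{[tert-butyl(dimethyl)silyl]oxymethyl}-3,9-dimethyl-9-(4-methylpent-3-en-1-yl)-4,4a,5,9a-tetrahydrocyclohepta[c]pyran-1,6(3H,9H)-dione
Product: 18 (4S,5S,6S)-2-{[tert-butyl(dimethyl)silyl]oxymethyl}-5-(hydroxymethyl)-6-[(2R)-2-hydroxypropyl]-4-methyl-4-(4-methylpent-3-en-1-yl)cyclohept-2-en-1-ol (both C1 epimers)
Conditions: LiAlH4 (3 equiv), THF, −20 → 0 °C; H2O, 15% aq. NaOH, H2O
Reagents that add atoms: none
Why: LiAlH4 reduces the lactone to the diol, freeing both arms, and the enone carbonyl by 1,2-addition. The silyl ether survives, and the C1 carbinol configuration is irrelevant because C1 is reoxidised in step 11.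

Step 11
Reactants: 18 (4S,5S,6S)-2-{[tert-butyl(dimethyl)silyl]oxymethyl}-5-(hydroxymethyl)-6-[(2R)-2-hydroxypropyl]-4-methyl-4-(4-methylpent-3-en-1-yl)cyclohept-2-en-1-ol
Product: 19 (1S,2S,7S)-4-{[tert-butyl(dimethyl)silyl]oxymethyl}-2-methyl-2-(4-methylpent-3-en-1-yl)-5-oxo-7-(2-oxopropyl)cyclohept-3-ene-1-carbaldehyde
Conditions: Dess–Martin periodinane (4.5 equiv), NaHCO3, CH2Cl2, 0 → 23 °C
Reagents that add atoms: none
Why: One Dess–Martin oxidation of all three alcohols returns the C1 enone and gives the methyl ketone (erasing the stereocentre bought with 2) and the C5 aldehyde. The buffered, non-basic medium should protect C5 from epimerisation and suppress intramolecular aldol reaction.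

Step 12
Reactants: 19 (1S,2S,7S)-4-{[tert-butyl(dimethyl)silyl]oxymethyl}-2-methyl-2-(4-methylpent-3-en-1-yl)-5-oxo-7-(2-oxopropyl)cyclohept-3-ene-1-carbaldehyde
Product: 20 (4R,5R,6S)-2-{[tert-butyl(dimethyl)silyl]oxymethyl}-4-methyl-4-(4-methylpent-3-en-1-yl)-6-(2-oxopropyl)-5-[(E)-2-(4,4,5,5-tetramethyl-1,3,2-dioxaborolan-2-yl)ethenyl]cyclohept-2-en-1-one
Conditions: Cl2CHBpin (2 equiv), CrCl2 (8 equiv), LiI (4 equiv), THF, 23 °C
Reagents that add atoms: 2-(dichloromethyl)-4,4,5,5-tetramethyl-1,3,2-dioxaborolane ClC(Cl)B1OC(C)(C)C(C)(C)O1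
Why: Takai–Utimoto boryl-olefination: the geminal dichromium species adds to the aldehyde and eliminates to the (E)-alkenylboronate, with E selectivity highest for branched aldehydes. Ketones react far more slowly than aldehydes with this reagent.

Step 13
Reactants: 20 (4R,5R,6S)-2-{[tert-butyl(dimethyl)silyl]oxymethyl}-4-methyl-4-(4-methylpent-3-en-1-yl)-6-(2-oxopropyl)-5-[(E)-2-(4,4,5,5-tetramethyl-1,3,2-dioxaborolan-2-yl)ethenyl]cyclohept-2-en-1-one
Product: 21 potassium trifluoroborate corresponding to 20 (Bpin replaced by BF3K)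
Conditions: KHF2 (4.5 equiv), MeOH–H2O, 0 → 23 °C
Reagents that add atoms: potassium hydrogen difluoride F.[F-].[K+]
Why: Exchange of pinacol for fluoride gives the trifluoroborate without touching the alkene geometry; short exposure should leave the primary silyl ether in place.

Step 14
Reactants: 21 potassium trifluoroborate corresponding to 20; 22 3-methylbut-2-enoic acid
Product: 23 (E)-2-[(4R,5R,6S)-2-{[tert-butyl(dimethyl)silyl]oxymethyl}-4-methyl-4-(4-methylpent-3-en-1-yl)-1-oxo-6-(2-oxopropyl)cyclohept-2-en-5-yl]ethenyl 3-methylbut-2-enoate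
Conditions: 22 (1.5 equiv), CuBr (10 mol %), DMAP (20 mol %), 4 Å MS, O2 (1 atm), CH2Cl2, 40 °C
Reagents that add atoms: none
Why: Copper-catalysed oxidative C–O coupling of alkenyltrifluoroborates with carboxylic acids (Chan–Lam–Evans type) is stereoretentive, so the E geometry fixed in step 12 is transferred to the enol ester.

Step 15
Reactants: 23 (E)-2-[(4R,5R,6S)-2-{[tert-butyl(dimethyl)silyl]oxymethyl}-4-methyl-4-(4-methylpent-3-en-1-yl)-1-oxo-6-(2-oxopropyl)cyclohept-2-en-5-yl]ethenyl 3-methylbut-2-enoate
Product: 24 (E)-2-[(4R,5R,6S)-2-(hydroxymethyl)-4-methyl-4-(4-methylpent-3-en-1-yl)-1-oxo-6-(2-oxopropyl)cyclohept-2-en-5-yl]ethenyl 3-methylbut-2-enoate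
Conditions: HF·pyridine, pyridine, THF, 0 → 23 °C
Reagents that add atoms: none
Why: Buffered HF·pyridine cleaves the primary silyl ether; the enol ester, the enone and the trisubstituted alkene should be stable to it.

## Compound list

1 | ethyl prop-2-ynoate | CCOC(=O)C#C | starting material
2 | (R)-2-methyloxirane | C[C@@H]1CO1 | starting material
3 | ethyl (5R)-5-hydroxyhex-2-ynoate | CCOC(=O)C#CC[C@@H](C)O | intermediate
4 | ethyl (2Z,5R)-5-hydroxyhex-2-enoate | CCOC(=O)/C=C\C[C@@H](C)O | intermediate
5 | (6R)-6-methyl-5,6-dihydro-2H-pyran-2-one ((R)-parasorbic acid) | C[C@@H]1CC=CC(=O)O1 | intermediate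
6 | (3E)-4-methoxypent-3-en-2-one | CO/C(C)=C/C(C)=O | starting material
7 | (3E)-4-methoxy-2-(trimethylsilyloxy)penta-1,3-diene | CO/C(C)=C/C(=C)O[Si](C)(C)C | intermediate
8 | (3R,4aS,8aS)-8-methoxy-3,8-dimethyl-6-(trimethylsilyloxy)-3,4,4a,5,8,8a-hexahydro-1H-isochromen-1-one (both C8 epimers) | C[Si](C)(C)OC1=CC(C)(OC)[C@H]2C(=O)O[C@H](C)C[C@H]2C1 | intermediate
9 | (3R,4aS,8aS)-8-methoxy-3,8-dimethyl-3,4,4a,7,8,8a-hexahydro-1H-isochromene-1,6(5H)-dione (both C8 epimers) | O=C1CC(C)(OC)[C@H]2C(=O)O[C@H](C)C[C@H]2C1 | intermediate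
10 | (3R,4aS,8aS)-3,8-dimethyl-3,4,4a,5-tetrahydro-1H-isochromene-1,6(8aH)-dione | O=C1C=C(C)[C@H]2C(=O)O[C@H](C)C[C@H]2C1 | intermediate
11 | but-3-en-1-ylmagnesium bromide | C=CCC[Mg]Br | starting material
12 | (3R,4aS,8S,8aS)-8-(but-3-en-1-yl)-3,8-dimethyl-6-(trimethylsilyloxy)-3,4,4a,5,8,8a-hexahydro-1H-isochromen-1-one | C[Si](C)(C)OC1=C[C@](C)(CCC=C)[C@H]2C(=O)O[C@H](C)C[C@H]2C1 | intermediate
13 | dibromocarbene adduct of 12 across C6=C7 (cyclopropane carbons unassigned; both converge on 14) | C[Si](C)(C)OC12C(Br)(Br)C1[C@](C)(CCC=C)[C@H]1C(=O)O[C@H](C)C[C@H]1C2 | intermediate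
14 | (3R,4aS,9R,9aS)-7-bromo-9-(but-3-en-1-yl)-3,9-dimethyl-4,4a,5,9a-tetrahydrocyclohepta[c]pyran-1,6(3H,9H)-dione | O=C1C(Br)=C[C@](C)(CCC=C)[C@H]2C(=O)O[C@H](C)C[C@H]2C1 | intermediate
15 | (3R,4aS,9S,9aS)-9-(but-3-en-1-yl)-7-(hydroxymethyl)-3,9-dimethyl-4,4a,5,9a-tetrahydrocyclohepta[c]pyran-1,6(3H,9H)-dione | O=C1C(CO)=C[C@](C)(CCC=C)[C@H]2C(=O)O[C@H](C)C[C@H]2C1 | intermediate
16 | (3R,4aS,9S,9aS)-9-(but-3-en-1-yl)-7-{[tert-butyl(dimethyl)silyl]oxymethyl}-3,9-dimethyl-4,4a,5,9a-tetrahydrocyclohepta[c]pyran-1,6(3H,9H)-dione | O=C1C(CO[Si](C)(C)C(C)(C)C)=C[C@](C)(CCC=C)[C@H]2C(=O)O[C@H](C)C[C@H]2C1 | intermediate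
17 | (3R,4aS,9S,9aS)-7-{[tert-butyl(dimethyl)silyl]oxymethyl}-3,9-dimethyl-9-(4-methylpent-3-en-1-yl)-4,4a,5,9a-tetrahydrocyclohepta[c]pyran-1,6(3H,9H)-dione | O=C1C(CO[Si](C)(C)C(C)(C)C)=C[C@](C)(CCC=C(C)C)[C@H]2C(=O)O[C@H](C)C[C@H]2C1 | intermediate
18 | (4S,5S,6S)-2-{[tert-butyl(dimethyl)silyl]oxymethyl}-5-(hydroxymethyl)-6-[(2R)-2-hydroxypropyl]-4-methyl-4-(4-methylpent-3-en-1-yl)cyclohept-2-en-1-ol (both C1 epimers) | C[C@@H](O)C[C@H]1CC(O)C(CO[Si](C)(C)C(C)(C)C)=C[C@](C)(CCC=C(C)C)[C@H]1CO | intermediate
19 | (1S,2S,7S)-4-{[tert-butyl(dimethyl)silyl]oxymethyl}-2-methyl-2-(4-methylpent-3-en-1-yl)-5-oxo-7-(2-oxopropyl)cyclohept-3-ene-1-carbaldehyde | CC(=O)C[C@H]1CC(=O)C(CO[Si](C)(C)C(C)(C)C)=C[C@](C)(CCC=C(C)C)[C@H]1C=O | intermediate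
20 | (4R,5R,6S)-2-{[tert-butyl(dimethyl)silyl]oxymethyl}-4-methyl-4-(4-methylpent-3-en-1-yl)-6-(2-oxopropyl)-5-[(E)-2-(4,4,5,5-tetramethyl-1,3,2-dioxaborolan-2-yl)ethenyl]cyclohept-2-en-1-one | CC(=O)C[C@H]1CC(=O)C(CO[Si](C)(C)C(C)(C)C)=C[C@](C)(CCC=C(C)C)[C@H]1/C=C/B1OC(C)(C)C(C)(C)O1 | intermediate
21 | potassium trifluoroborate corresponding to 20 (Bpin replaced by BF3K; 4R,5R,6S; E) | CC(=O)C[C@H]1CC(=O)C(CO[Si](C)(C)C(C)(C)C)=C[C@](C)(CCC=C(C)C)[C@H]1/C=C/[B-](F)(F)F.[K+] | intermediate
22 | 3-methylbut-2-enoic acid | CC(C)=CC(=O)O | starting material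
23 | (E)-2-[(4R,5R,6S)-2-{[tert-butyl(dimethyl)silyl]oxymethyl}-4-methyl-4-(4-methylpent-3-en-1-yl)-1-oxo-6-(2-oxopropyl)cyclohept-2-en-5-yl]ethenyl 3-methylbut-2-enoate | CC(=O)C[C@H]1CC(=O)C(CO[Si](C)(C)C(C)(C)C)=C[C@](C)(CCC=C(C)C)[C@H]1/C=C/OC(=O)C=C(C)C | intermediate
24 | (E)-2-[(4R,5R,6S)-2-(hydroxymethyl)-4-methyl-4-(4-methylpent-3-en-1-yl)-1-oxo-6-(2-oxopropyl)cyclohept-2-en-5-yl]ethenyl 3-methylbut-2-enoate (ring locants of the parent cyclohept-2-en-1-one) | CC(=O)C[C@H]1CC(=O)C(CO)=C[C@](C)(CCC=C(C)C)[C@H]1/C=C/OC(=O)C=C(C)C | target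

## Step count and least certain steps

Total: 15 steps. Longest linear sequence: 14 steps (steps 1, 2 and 4 to 15); step 3 is a one-step side branch.

**Step 4 (key step).**
- What may go wrong: the cycloaddition may stall because the unsaturated δ-lactone is a weak dienophile and the diene terminus is fully substituted. The diene may then be lost by thermal desilylation or polymerisation, and facial selectivity may erode at 140 °C.
- Fallback: a stepwise annulation that sets out from 5 and 7 and comes back at 10. Mukaiyama–Michael addition of 7 to 5 (TiCl4, CH2Cl2, −78 °C), again anti to the methyl group, should give (4S,6R)-4-[(3E)-4-methoxy-2-oxopent-3-en-1-yl]-6-methyloxan-2-one F1. With LiN(SiMe3)2 (THF, −78 → 0 °C) the lactone enolate of F1 should add to the β-methoxy enone (6-endo Michael) and expel methoxide to give 10.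

**Step 6.**
- What may go wrong: the carbene may add to the terminal alkene, KOtBu may cleave the silyl enol ether before cyclopropanation, or base may epimerise the ring-fusion carbon next to the lactone carbonyl.
- Fallback: from 12 back to 15 without a dihalocarbene.
  - Et2Zn and CH2I2 (CH2Cl2, 0 °C) should give the siloxycyclopropane F2.
  - FeCl3 in DMF should open it oxidatively to the β-chloro ketone F3 (Ito–Saegusa ring expansion).
  - NaOAc in MeOH should eliminate HCl to the cycloheptenone F4.
  - Iodine and pyridine should give the 2-iodoenone F5.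
  - The Stille coupling of step 7 then leads to 15.

**Step 12.**
- What may go wrong: the bulky boryl dichromium reagent may add too slowly to the neopentylic, α-branched aldehyde, leaving time for reduction, aldol reaction with the methyl ketone or epimerisation at C5.
- Fallback: from 19 back to 20, making the C–B bond by cross-coupling instead of by olefination. Takai iodo-olefination (CHI3, CrCl2, THF–dioxane) should give the (E)-vinyl iodide F6. Stereoretentive Miyaura borylation (B2pin2, PdCl2(dppf), KOAc, DMSO, 60 °C) should then give 20.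

**Step 14.**
- What may go wrong: protodeboronation or oxidative homocoupling of 21 may outrun C–O bond formation, and some E/Z erosion is possible under the oxidative copper conditions.
- Fallback: from 20 back to 23 through the enol of an aldehyde. Oxidation of 20 (NaBO3·4H2O, THF–H2O) should give the homologous aldehyde F7. Acylation of its enol with 3-methylbut-2-enoic anhydride (Et3N, DMAP, CH2Cl2) should favour the E enol ester because of the bulky C5 substituent; the E isomer 23 is separated from any Z isomer.

## Further compounds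

F1 | step 4 | (4S,6R)-4-[(3E)-4-methoxy-2-oxopent-3-en-1-yl]-6-methyloxan-2-one | C[C@@H]1C[C@@H](CC(=O)/C=C(\C)OC)CC(=O)O1
F2 | step 6 | methylene (cyclopropane) adduct of 12 across C6=C7 (cyclopropane carbons unassigned) | C[Si](C)(C)OC12CC1[C@](C)(CCC=C)[C@H]1C(=O)O[C@H](C)C[C@H]1C2
F3 | step 6 | 9-(but-3-en-1-yl)-8-chloro-3,9-dimethylhexahydrocyclohepta[c]pyran-1,6-dione (C8 unassigned; other centres as in 14) | O=C1CC(Cl)[C@](C)(CCC=C)[C@H]2C(=O)O[C@H](C)C[C@H]2C1
F4 | step 6 | 9-(but-3-en-1-yl)-3,9-dimethyl-4,4a,5,9a-tetrahydrocyclohepta[c]pyran-1,6(3H,9H)-dione (stereocentres as in 14) | O=C1C=C[C@](C)(CCC=C)[C@H]2C(=O)O[C@H](C)C[C@H]2C1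
F5 | step 6 | 9-(but-3-en-1-yl)-7-iodo-3,9-dimethyl-4,4a,5,9a-tetrahydrocyclohepta[c]pyran-1,6(3H,9H)-dione (stereocentres as in 14) | O=C1C(I)=C[C@](C)(CCC=C)[C@H]2C(=O)O[C@H](C)C[C@H]2C1
F6 | step 12 | (4R,5R,6S)-2-{[tert-butyl(dimethyl)silyl]oxymethyl}-5-[(E)-2-iodoethenyl]-4-methyl-4-(4-methylpent-3-en-1-yl)-6-(2-oxopropyl)cyclohept-2-en-1-one | CC(=O)C[C@H]1CC(=O)C(CO[Si](C)(C)C(C)(C)C)=C[C@](C)(CCC=C(C)C)[C@H]1/C=C/I
F7 | step 14 | 2-[2-{[tert-butyl(dimethyl)silyl]oxymethyl}-4-methyl-4-(4-methylpent-3-en-1-yl)-1-oxo-6-(2-oxopropyl)cyclohept-2-en-5-yl]acetaldehyde (ring stereocentres as in 24) | CC(=O)C[C@H]1CC(=O)C(CO[Si](C)(C)C(C)(C)C)=C[C@](C)(CCC=C(C)C)[C@H]1CC=O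
A1 | alternative 1 | 2-{[tert-butyl(dimethyl)silyl]oxymethyl}-3-(2-methylpropoxy)cyclohept-2-en-1-one | CC(C)COC1=C(CO[Si](C)(C)C(C)(C)C)C(=O)CCCC1
A2 | alternative 1 | 2-{[tert-butyl(dimethyl)silyl]oxymethyl}-7-methyl-7-(4-methylpent-3-en-1-yl)-3-(2-methylpropoxy)cyclohept-2-en-1-one (C7 configured as C4 of 24) | CC(C)COC1=C(CO[Si](C)(C)C(C)(C)C)C(=O)[C@](C)(CCC=C(C)C)CCC1
A3 | alternative 2 | methyl (3Z)-2-diazo-4,8-dimethylnona-3,7-dienoate | COC(=O)C(=[N+]=[N-])/C=C(/C)CCC=C(C)C
A4 | alternative 2 | (1E,3E)-1,5-bis(triethylsilyloxy)penta-1,3-diene | CC[Si](CC)(CC)O/C=C/C=C/CO[Si](CC)(CC)CC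
A5 | alternative 2 | methyl 3-methyl-3-(4-methylpent-3-en-1-yl)-7-(triethylsilyloxy)-4-[(triethylsilyloxy)methyl]cyclohepta-1,5-diene-1-carboxylate (C3 and C4 configured as C4 and C5 of 24; siloxy group cis to the C4 arm) | COC(=O)C1=C[C@](C)(CCC=C(C)C)[C@@H](CO[Si](CC)(CC)CC)C=C[C@H]1O[Si](CC)(CC)CC
A6 | alternative 3 | (2Z)-3,7-dimethylocta-2,6-dien-1-yl 4-[2-(3-{[tert-butyl(dimethyl)silyl]oxy}prop-1-en-2-yl)-1,3-dioxolan-2-yl]butanoate | C=C(CO[Si](C)(C)C(C)(C)C)C1(CCCC(=O)OC/C=C(/C)CCC=C(C)C)OCCO1
A7 | alternative 3 | 2-{2-[2-(3-{[tert-butyl(dimethyl)silyl]oxy}prop-1-en-2-yl)-1,3-dioxolan-2-yl]ethyl}-3-ethenyl-3,7-dimethyloct-6-enoic acid (C2 and C3 configured as C5 and C4 of 24) | OC(=O)[C@@H](CCC1(OCCO1)C(=C)CO[Si](C)(C)C(C)(C)C)[C@@](C)(CCC=C(C)C)C=C
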